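**Strategy.** The upper C ring is disconnected at O1–C2 and, decisively, on both sides of its C3–C4 bond: C3 is a carbinol carbon and C4 a diaryl methine bonded to A-ring C4a and to C8 of the lower catechin unit. One palladium-catalysed conjunctive coupling exploits this pattern, joining a (Z)-vinyl boronate on catechin C8, a 1-arylvinyllithium (the C2/B-ring carbon) and the A-ring bromide; it forms C2–C3 and C4–C4a by anti addition, sets both stereocentres and leaves boron on C3 as a masked hydroxyl. The precursor is penta-O-benzylcatechin bearing a cis-CH=CH–B(diol) group at C8; chelation-controlled ketone reduction and Mitsunobu closure complete the ring.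

Key step: step 12

Assumption: the target is epigallocatechin-(4β→8)-catechin (upper unit 2R,3R,4R, i.e. 2,3-cis-3,4-trans; lower unit 2R,3S); atoms of the future upper unit keep their flavan numbers (C2, C3, C4, C4a) in the open-chain intermediates, and "catechin-8-yl" means the (2R,3S)-3,5,7,3',4'-penta-O-benzylcatechin unit bonded through C8.
Assumption: 3,4,5-tris(benzyloxy)benzoic acid and both antipodes of MandyPhos are catalogue items; the antipode that leads to 3R,4R is fixed in one comparison run of step 12.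
Remark on the design: boron carries the bulky cis-1,2-dimethylacenaphthene-1,2-diol ("mac") ester, because β-substituted alkenyl boronates of small diols divert to direct Suzuki coupling. The A-ring bromide is the symmetric tris-MOM ether, because it brominates to a single isomer and either ortho oxygen closes the same pyran ring. C3–O is benzylated before alkene cleavage, because a free C3 hydroxyl would expose C2–C3 to periodate.

Step 1
Reactants: 1 (+)-catechin
Product: 2 5,7,3',4'-tetra-O-benzyl-(+)-catechin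
Conditions: BnBr (4.4 equiv), K2CO3, DMF, 0 °C → rt
Reagents that add atoms: benzyl bromide BrCc1ccccc1
Why: Williamson etherification with a carbonate base should alkylate only the four phenols, leaving the secondary 3-OH and both stereocentres untouched.

Step 2
Reactants: 2 5,7,3',4'-tetra-O-benzyl-(+)-catechin
Product: 3 8-bromo-5,7,3',4'-tetra-O-benzylcatechin
Conditions: NBS (1.0 equiv), CH2Cl2, −45 °C → rt
Reagents that add atoms: N-bromosuccinimide O=C1CCC(=O)N1Br
Why: Electrophilic aromatic bromination of the trioxygenated ring should go to C8, which is flanked by the ring oxygen and only one benzyloxy group and is therefore less shielded than C6.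

Step 3
Reactants: 3 8-bromo-5,7,3',4'-tetra-O-benzylcatechin
Product: 4 8-bromo-3,5,7,3',4'-penta-O-benzylcatechin
Conditions: NaH, BnBr, DMF, 0 °C → rt
Reagents that add atoms: benzyl bromide BrCc1ccccc1
Why: Williamson etherification of the secondary alkoxide removes the last acidic proton before the organolithium steps, and the aryl bromide is inert to NaH.

Step 4
Reactants: 4 8-bromo-3,5,7,3',4'-penta-O-benzylcatechin
Product: 6 3,5,7,3',4'-penta-O-benzylcatechin-8-carbaldehyde, via 8-lithio-penta-O-benzylcatechin 5 (not isolated)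
Conditions: n-BuLi, THF, −78 °C; then DMF, −78 → 0 °C; aq. NH4Cl
Reagents that add atoms: N,N-dimethylformamide CN(C)C=O
Why: Bromine–lithium exchange at −78 °C outruns benzylic deprotonation, and the aryllithium is formylated by DMF (Bouveault aldehyde synthesis).

Step 5
Reactants: 6 3,5,7,3',4'-penta-O-benzylcatechin-8-carbaldehyde
Product: 7 8-ethynyl-3,5,7,3',4'-penta-O-benzylcatechin
Conditions: dimethyl (1-diazo-2-oxopropyl)phosphonate, K2CO3, MeOH/THF, 0 °C → rt
Reagents that add atoms: Ohira–Bestmann reagent CC(=O)C(=[N+]=[N-])P(=O)(OC)OC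
Why: Seyferth–Gilbert homologation in its Ohira–Bestmann form converts the aldehyde into the terminal alkyne under mild carbonate conditions that cannot touch the catechin stereocentres.

Step 6
Reactants: 8 acenaphthoquinone
Product: 9 cis-1,2-dimethyl-1,2-dihydroacenaphthylene-1,2-diol (mac diol)
Conditions: AlMe3 (2.5 equiv), toluene, 0 °C → rt; aqueous work-up; recrystallisation
Reagents that add atoms: trimethylaluminium C[Al](C)C
Why: Double 1,2-addition of organoaluminium methyl to the 1,2-dione should give mainly the cis (meso) diol, since the second methyl enters anti to the aluminium alkoxide formed first, and crystallisation removes any trans diol, which cannot form a cyclic boronate.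

Step 7
Reactants: 7 8-ethynyl-3,5,7,3',4'-penta-O-benzylcatechin; 9 mac diol
Product: 11 (Z)-2-(penta-O-benzylcatechin-8-yl)vinylboronic acid mac ester, via catechol boronate 10 (not isolated)
Conditions: catecholborane, [Rh(cod)Cl]2 (cat.), P(i-Pr)3 (cat.), Et3N, cyclohexane/THF, rt; then 9, rt
Reagents that add atoms: catecholborane B1Oc2ccccc2O1
Why: Rhodium-catalysed trans-hydroboration of the terminal alkyne runs through a rhodium vinylidene (1,2-hydrogen shift), which places boron cis to the aryl group and so sets the Z geometry, and the labile catechol ester is transesterified in the same flask by diol 9.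

Step 8
Reactants: 12 3,4,5-tris(benzyloxy)benzoic acid
Product: 13 1-[3,4,5-tris(benzyloxy)phenyl]ethan-1-one
Conditions: MeLi (2.2 equiv), THF, 0 °C → rt; aq. NH4Cl
Reagents that add atoms: methyllithium [Li]C
Why: Addition of methyllithium to the lithium carboxylate stops at the gem-diolate dianion, which collapses to the methyl ketone only on work-up (ketone synthesis from a carboxylic acid and an organolithium).

Step 9
Reactants: 13 1-[3,4,5-tris(benzyloxy)phenyl]ethan-1-one
Product: 14 1,2,3-tris(benzyloxy)-5-(1-bromovinyl)benzene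
Conditions: (PhO)3P, Br2, CH2Cl2, −60 °C; then Et3N, 13, −60 °C → rt, then 40 °C
Reagents that add atoms: bromine BrBr
Why: Ketone-to-vinyl-bromide conversion with the triphenyl phosphite–bromine reagent (O-phosphonium activation, bromide addition, amine-induced elimination) delivers bromine as a P(V) complex and should spare the electron-rich ring; only the methyl side can enolise, so only the 1-bromovinyl isomer can form.

Step 10
Reactants: 15 phloroglucinol
Product: 16 1,3,5-tris(methoxymethoxy)benzene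
Conditions: NaH, MOMCl, DMF, 0 °C → rt
Reagents that add atoms: chloromethyl methyl ether COCCl
Why: Williamson-type O-alkylation of the triphenoxide with the hard electrophile MOMCl in DMF should favour the tris-acetal over C-alkylation.

Step 11
Reactants: 16 1,3,5-tris(methoxymethoxy)benzene
Product: 17 2-bromo-1,3,5-tris(methoxymethoxy)benzene
Conditions: NBS (1.0 equiv), NaHCO3, CH2Cl2, −20 → 0 °C
Reagents that add atoms: N-bromosuccinimide O=C1CCC(=O)N1Br
Why: Electrophilic aromatic bromination of a ring whose three free positions are equivalent can give only one monobromide, and one equivalent of NBS at low temperature with a bicarbonate buffer should avoid dibromination and acetal loss.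

Step 12
Reactants: 14 1,2,3-tris(benzyloxy)-5-(1-bromovinyl)benzene; 11 (Z)-2-(penta-O-benzylcatechin-8-yl)vinylboronic acid mac ester; 17 2-bromo-1,3,5-tris(methoxymethoxy)benzene
Product: 20 (3R,4R)-2-[3,4,5-tris(benzyloxy)phenyl]-4-[2,4,6-tris(methoxymethoxy)phenyl]-4-(penta-O-benzylcatechin-8-yl)but-1-en-3-ylboronic acid mac ester, via 1-arylvinyllithium 18 (not isolated), via lithium ate complex 19 (not isolated)
Conditions: 14, t-BuLi (2.0 equiv), Et2O/THF, −78 °C; then 11, −78 °C → rt; then 17, Pd(OAc)2 (5 mol%), MandyPhos (one antipode, 6 mol%), KOTf (3 equiv), THF, 60 °C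
Reagents that add atoms: none
Why: Proposed new method: the vinyllithium 18 adds to boron of 11 to give the four-coordinate bis(alkenyl)borate 19; the arylpalladium(II) species from oxidative addition of 17 binds the (Z)-alkene and induces a 1,2-shift of the arylvinyl group from boron to C3 on the face opposite to palladium, and reductive elimination from the resulting C4–Pd–aryl unit then forms C4–C4a. The closest known reaction type is the palladium/chiral bisphosphine conjunctive cross-coupling of alkenylboron ate complexes (1,2-metallate shift), known with β-substituted alkenyl boronates of hindered diols and with alkenyl migrating groups, but not with a β-aryl acceptor and an aryl halide that are both di-ortho-substituted. No ring is closed in this step. C3 and C4 are set together: the anti relationship of the migrating carbon and palladium across the (Z)-alkene, followed by stereoretentive reductive elimination, fixes the relative configuration (3,4-trans after oxidation), and the antipode of MandyPhos selects the alkene face and hence the absolute 3R,4R sense over the weak bias of the remote catechin centres. The step needs conjunctive coupling to beat direct Suzuki transfer of either alkenyl group, for which the bulky mac diol on boron is installed, and it needs the catechinyl alkene, not the arylvinyl group, to act as acceptor, which should be favoured because the alternative shift would build a fully substituted benzylic C–B centre. KOTf removes bromide, which would otherwise occupy the palladium site needed for alkene binding.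

Step 13
Reactants: 20 (3R,4R)-open-chain C3 mac boronate
Product: 21 (3R,4R)-2-[3,4,5-tris(benzyloxy)phenyl]-4-[2,4,6-tris(methoxymethoxy)phenyl]-4-(penta-O-benzylcatechin-8-yl)but-1-en-3-ol
Conditions: 30% H2O2, 3 M aq. NaOH, THF, 0 °C → rt
Reagents that add atoms: hydrogen peroxide OO
Why: Alkaline peroxide oxidation of the boronate (1,2-migration of C3 from boron to oxygen) replaces C–B by C–OH with retention, so the C3 configuration is carried over unchanged and without allylic transposition.

Step 14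
Reactants: 21 (3R,4R)-allylic alcohol
Product: 22 (3R,4R)-3-(benzyloxy)-2-[3,4,5-tris(benzyloxy)phenyl]-4-[2,4,6-tris(methoxymethoxy)phenyl]-4-(penta-O-benzylcatechin-8-yl)but-1-ene
Conditions: NaH, BnBr, Bu4NI (cat.), DMF, 0 °C → rt
Reagents that add atoms: benzyl bromide BrCc1ccccc1
Why: Williamson etherification blocks O3 so that the coming periodate step cannot cut C2–C3, and it supplies the chelating α-alkoxy group for the reduction.

Step 15
Reactants: 22 (3R,4R)-3-benzyloxy alkene
Product: 24 (2R,3R)-2-(benzyloxy)-1-[3,4,5-tris(benzyloxy)phenyl]-3-[2,4,6-tris(methoxymethoxy)phenyl]-3-(penta-O-benzylcatechin-8-yl)propan-1-one, via 1,2-diol 23 (not isolated)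
Conditions: OsO4 (cat.), NaIO4 (4 equiv), 2,6-lutidine, dioxane/H2O, rt
Reagents that add atoms: osmium tetroxide O=[Os](=O)(=O)=O (oxygen donor, regenerated by sodium periodate [Na+].[O-]I(=O)(=O)=O)
Why: Lemieux–Johnson oxidation (osmylation of the 1,1-disubstituted alkene, then periodate cleavage of the diol) is chosen over ozonolysis because trialkoxyarenes compete with the styrene for ozone, and the lutidine buffer protects the acetals and the enolisable C3 centre.

Step 16
Reactants: 24 α-benzyloxy aryl ketone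
Product: 25 (1S,2R,3R)-2-(benzyloxy)-1-[3,4,5-tris(benzyloxy)phenyl]-3-[2,4,6-tris(methoxymethoxy)phenyl]-3-(penta-O-benzylcatechin-8-yl)propan-1-ol
Conditions: Zn(BH4)2, Et2O/CH2Cl2, −40 → 0 °C; aq. NH4Cl
Reagents that add atoms: none
Why: Chelation-controlled borohydride reduction (Cram chelate): zinc bridges the carbonyl and the α-benzyloxy oxygen and hydride enters from the side of the C3 hydrogen, away from the diarylmethyl group, which should give the anti (erythro) carbinol, flavan 2S.

Step 17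
Reactants: 25 (1S,2R,3R)-carbinol
Product: 27 (1S,2R,3R)-2-(benzyloxy)-1-[3,4,5-tris(benzyloxy)phenyl]-3-(2,4,6-trihydroxyphenyl)-3-(penta-O-benzylcatechin-8-yl)propan-1-ol, via tetrakis(trimethylsilyl) ether 26 (not isolated)
Conditions: TMSOTf, 2,2'-bipyridyl, CH2Cl2, 0 °C → rt; then H2O/THF, rt
Reagents that add atoms: none
Why: Non-acidic cleavage of aryl MOM ethers by silyl triflate and bipyridyl (silyl transfer to the acetal, capture of the methoxymethyl cation by the pyridine base, hydrolysis of the silyl ethers) should free the three phenols without ionising the electron-rich benzylic carbinol or touching benzyl ethers.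

Step 18
Reactants: 27 (1S,2R,3R)-tetraol
Product: 28 3-O-benzyl-3',4',5'-tri-O-benzylepigallocatechin-(4β→8)-3,5,7,3',4'-penta-O-benzylcatechin
Conditions: PPh3, DIAD, THF (0.01 M), 0 °C (betaine formed before 27 is added)
Reagents that add atoms: none
Why: Intramolecular Mitsunobu etherification: an ortho phenoxide displaces the benzylic oxyphosphonium in a 6-exo closure with inversion, turning 2S into 2R (2,3-cis), and either ortho hydroxyl gives the same ring.

Step 19
Reactants: 28 nona-O-benzyl dimer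
Product: 29 epigallocatechin-(4β→8)-catechin (CNP0225927.1)
Conditions: H2 (1 atm), Pd(OH)2/C, THF/MeOH/H2O, rt
Reagents that add atoms: none
Why: Hydrogenolysis of the nine benzyl ethers over Pearlman's catalyst under neutral conditions should leave the C4–C8 bond, the pyran C–O bonds and all five stereocentres intact.

**Compound list**

1 | (+)-catechin, (2R,3S) | O[C@H]1Cc2c(O)cc(O)cc2O[C@@H]1c1ccc(O)c(O)c1 | starting material
2 | 5,7,3',4'-tetra-O-benzyl-(+)-catechin, (2R,3S), 3-OH free | O[C@H]1Cc2c(OCc3ccccc3)cc(OCc3ccccc3)cc2O[C@@H]1c1ccc(OCc2ccccc2)c(OCc2ccccc2)c1 | intermediate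
3 | 8-bromo-5,7,3',4'-tetra-O-benzylcatechin, (2R,3S) | Brc1c(OCc3ccccc3)cc(OCc3ccccc3)c2c1O[C@H](c1ccc(OCc3ccccc3)c(OCc3ccccc3)c1)[C@@H](O)C2 | intermediate
4 | 8-bromo-3,5,7,3',4'-penta-O-benzylcatechin, (2R,3S) | Brc1c(OCc3ccccc3)cc(OCc3ccccc3)c2c1O[C@H](c1ccc(OCc3ccccc3)c(OCc3ccccc3)c1)[C@@H](OCc3ccccc3)C2 | intermediate
5 | 8-lithio-3,5,7,3',4'-penta-O-benzylcatechin (not isolated) | [Li]c1c(OCc3ccccc3)cc(OCc3ccccc3)c2c1O[C@H](c1ccc(OCc3ccccc3)c(OCc3ccccc3)c1)[C@@H](OCc3ccccc3)C2 | intermediate
6 | 3,5,7,3',4'-penta-O-benzylcatechin-8-carbaldehyde, (2R,3S) | O=Cc1c(OCc3ccccc3)cc(OCc3ccccc3)c2c1O[C@H](c1ccc(OCc3ccccc3)c(OCc3ccccc3)c1)[C@@H](OCc3ccccc3)C2 | intermediate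
7 | 8-ethynyl-3,5,7,3',4'-penta-O-benzylcatechin, (2R,3S) | C#Cc1c(OCc3ccccc3)cc(OCc3ccccc3)c2c1O[C@H](c1ccc(OCc3ccccc3)c(OCc3ccccc3)c1)[C@@H](OCc3ccccc3)C2 | intermediate
8 | acenaphthoquinone (acenaphthylene-1,2-dione) | O=C1C(=O)c2cccc3cccc1c23 | starting material
9 | cis-1,2-dimethyl-1,2-dihydroacenaphthylene-1,2-diol (mac diol, meso) | O[C@]1(C)c2cccc3cccc(c23)[C@]1(C)O | intermediate
10 | 2-[(Z)-2-(penta-O-benzylcatechin-8-yl)vinyl]-1,3,2-benzodioxaborole (catechol boronate, not isolated) | B1(Oc2ccccc2O1)/C=C\c1c(OCc3ccccc3)cc(OCc3ccccc3)c2c1O[C@H](c1ccc(OCc3ccccc3)c(OCc3ccccc3)c1)[C@@H](OCc3ccccc3)C2 | intermediate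
11 | (Z)-2-(penta-O-benzylcatechin-8-yl)vinylboronic acid ester of diol 9 (mac ester) | B1(O[C@]2(C)c3cccc4cccc(c34)[C@]2(C)O1)/C=C\c1c(OCc3ccccc3)cc(OCc3ccccc3)c2c1O[C@H](c1ccc(OCc3ccccc3)c(OCc3ccccc3)c1)[C@@H](OCc3ccccc3)C2 | intermediate
12 | 3,4,5-tris(benzyloxy)benzoic acid | OC(=O)c1cc(OCc2ccccc2)c(OCc2ccccc2)c(OCc2ccccc2)c1 | starting material
13 | 1-[3,4,5-tris(benzyloxy)phenyl]ethan-1-one | CC(=O)c1cc(OCc2ccccc2)c(OCc2ccccc2)c(OCc2ccccc2)c1 | intermediate
14 | 1,2,3-tris(benzyloxy)-5-(1-bromovinyl)benzene | BrC(=C)c1cc(OCc2ccccc2)c(OCc2ccccc2)c(OCc2ccccc2)c1 | intermediate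
15 | phloroglucinol | Oc1cc(O)cc(O)c1 | starting material
16 | 1,3,5-tris(methoxymethoxy)benzene | COCOc1cc(OCOC)cc(OCOC)c1 | intermediate
17 | 2-bromo-1,3,5-tris(methoxymethoxy)benzene | Brc1c(OCOC)cc(OCOC)cc1OCOC | intermediate
18 | 1-[3,4,5-tris(benzyloxy)phenyl]vinyllithium (not isolated) | [Li]C(=C)c1cc(OCc2ccccc2)c(OCc2ccccc2)c(OCc2ccccc2)c1 | intermediate
19 | lithium borate (ate complex) from 11 and 18, with the mac diol, the (Z)-catechinylvinyl and the 1-arylvinyl group on boron; configuration at boron undefined (not isolated) | [Li+].C=C(c1cc(OCc2ccccc2)c(OCc2ccccc2)c(OCc2ccccc2)c1)[B-]1(O[C@]2(C)c3cccc4cccc(c34)[C@]2(C)O1)/C=C\c1c(OCc3ccccc3)cc(OCc3ccccc3)c2c1O[C@H](c1ccc(OCc3ccccc3)c(OCc3ccccc3)c1)[C@@H](OCc3ccccc3)C2 | intermediate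
20 | (3R,4R)-2-[3,4,5-tris(benzyloxy)phenyl]-4-[2,4,6-tris(methoxymethoxy)phenyl]-4-(penta-O-benzylcatechin-8-yl)but-1-en-3-ylboronic acid mac ester (boron on C3, diaryl methine C4, 2-methylene) | C=C(c1cc(OCc2ccccc2)c(OCc2ccccc2)c(OCc2ccccc2)c1)[C@H](B1O[C@]2(C)c3cccc4cccc(c34)[C@]2(C)O1)[C@H](c1c(OCOC)cc(OCOC)cc1OCOC)c1c(OCc3ccccc3)cc(OCc3ccccc3)c2c1O[C@H](c1ccc(OCc3ccccc3)c(OCc3ccccc3)c1)[C@@H](OCc3ccccc3)C2 | intermediate
21 | (3R,4R)-2-[3,4,5-tris(benzyloxy)phenyl]-4-[2,4,6-tris(methoxymethoxy)phenyl]-4-(penta-O-benzylcatechin-8-yl)but-1-en-3-ol | C=C(c1cc(OCc2ccccc2)c(OCc2ccccc2)c(OCc2ccccc2)c1)[C@H](O)[C@H](c1c(OCOC)cc(OCOC)cc1OCOC)c1c(OCc3ccccc3)cc(OCc3ccccc3)c2c1O[C@H](c1ccc(OCc3ccccc3)c(OCc3ccccc3)c1)[C@@H](OCc3ccccc3)C2 | intermediate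
22 | (3R,4R)-3-(benzyloxy)-2-[3,4,5-tris(benzyloxy)phenyl]-4-[2,4,6-tris(methoxymethoxy)phenyl]-4-(penta-O-benzylcatechin-8-yl)but-1-ene | C=C(c1cc(OCc2ccccc2)c(OCc2ccccc2)c(OCc2ccccc2)c1)[C@H](OCc1ccccc1)[C@H](c1c(OCOC)cc(OCOC)cc1OCOC)c1c(OCc3ccccc3)cc(OCc3ccccc3)c2c1O[C@H](c1ccc(OCc3ccccc3)c(OCc3ccccc3)c1)[C@@H](OCc3ccccc3)C2 | intermediate
23 | (3R,4R)-3-(benzyloxy)-2-[3,4,5-tris(benzyloxy)phenyl]-4-[2,4,6-tris(methoxymethoxy)phenyl]-4-(penta-O-benzylcatechin-8-yl)butane-1,2-diol, C2 epimers (not isolated) | OCC(O)(c1cc(OCc2ccccc2)c(OCc2ccccc2)c(OCc2ccccc2)c1)[C@H](OCc1ccccc1)[C@H](c1c(OCOC)cc(OCOC)cc1OCOC)c1c(OCc3ccccc3)cc(OCc3ccccc3)c2c1O[C@H](c1ccc(OCc3ccccc3)c(OCc3ccccc3)c1)[C@@H](OCc3ccccc3)C2 | intermediate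
24 | (2R,3R)-2-(benzyloxy)-1-[3,4,5-tris(benzyloxy)phenyl]-3-[2,4,6-tris(methoxymethoxy)phenyl]-3-(penta-O-benzylcatechin-8-yl)propan-1-one (flavan C2 ketone, 3R,4R) | O=C(c1cc(OCc2ccccc2)c(OCc2ccccc2)c(OCc2ccccc2)c1)[C@H](OCc1ccccc1)[C@H](c1c(OCOC)cc(OCOC)cc1OCOC)c1c(OCc3ccccc3)cc(OCc3ccccc3)c2c1O[C@H](c1ccc(OCc3ccccc3)c(OCc3ccccc3)c1)[C@@H](OCc3ccccc3)C2 | intermediate
25 | (1S,2R,3R)-2-(benzyloxy)-1-[3,4,5-tris(benzyloxy)phenyl]-3-[2,4,6-tris(methoxymethoxy)phenyl]-3-(penta-O-benzylcatechin-8-yl)propan-1-ol (flavan 2S,3R,4R) | O[C@@H](c1cc(OCc2ccccc2)c(OCc2ccccc2)c(OCc2ccccc2)c1)[C@H](OCc1ccccc1)[C@H](c1c(OCOC)cc(OCOC)cc1OCOC)c1c(OCc3ccccc3)cc(OCc3ccccc3)c2c1O[C@H](c1ccc(OCc3ccccc3)c(OCc3ccccc3)c1)[C@@H](OCc3ccccc3)C2 | intermediate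
26 | tetrakis(trimethylsilyl) ether of 27 (three aryl O–TMS and the C1 O–TMS; not isolated) | C[Si](C)(C)O[C@@H](c1cc(OCc2ccccc2)c(OCc2ccccc2)c(OCc2ccccc2)c1)[C@H](OCc1ccccc1)[C@H](c1c(O[Si](C)(C)C)cc(O[Si](C)(C)C)cc1O[Si](C)(C)C)c1c(OCc3ccccc3)cc(OCc3ccccc3)c2c1O[C@H](c1ccc(OCc3ccccc3)c(OCc3ccccc3)c1)[C@@H](OCc3ccccc3)C2 | intermediate
27 | (1S,2R,3R)-2-(benzyloxy)-1-[3,4,5-tris(benzyloxy)phenyl]-3-(2,4,6-trihydroxyphenyl)-3-(penta-O-benzylcatechin-8-yl)propan-1-ol | O[C@@H](c1cc(OCc2ccccc2)c(OCc2ccccc2)c(OCc2ccccc2)c1)[C@H](OCc1ccccc1)[C@H](c1c(O)cc(O)cc1O)c1c(OCc3ccccc3)cc(OCc3ccccc3)c2c1O[C@H](c1ccc(OCc3ccccc3)c(OCc3ccccc3)c1)[C@@H](OCc3ccccc3)C2 | intermediate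
28 | 3-O-benzyl-3',4',5'-tri-O-benzylepigallocatechin-(4β→8)-3,5,7,3',4'-penta-O-benzylcatechin (upper unit 2R,3R,4R, 5-OH and 7-OH free) | Oc1cc(O)c2c(c1)O[C@H](c1cc(OCc3ccccc3)c(OCc3ccccc3)c(OCc3ccccc3)c1)[C@H](OCc3ccccc3)[C@H]2c1c(OCc3ccccc3)cc(OCc3ccccc3)c2c1O[C@H](c1ccc(OCc3ccccc3)c(OCc3ccccc3)c1)[C@@H](OCc3ccccc3)C2 | intermediate
29 | epigallocatechin-(4β→8)-catechin, upper unit (2R,3R,4R), lower unit (2R,3S) | Oc1cc(O)c2c(c1)O[C@H](c1cc(O)c(O)c(O)c1)[C@H](O)[C@H]2c1c(O)cc(O)c2c1O[C@H](c1ccc(O)c(O)c1)[C@@H](O)C2 | target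

**Step count.** Total: 19 steps. Longest linear sequence: 14 steps from (+)-catechin (steps 1–5, 7, 12–19).

**Steps most likely to fail**

1. Step 12 (proposed new method). Four processes could defeat it:
   - direct Suzuki-type transfer of either alkenyl group from the borate to arylpalladium;
   - activation of the 1-arylvinyl group, so that the catechinylvinyl group migrates instead;
   - β-hydride elimination from the crowded C4–palladium intermediate before the slow reductive elimination to a di-ortho-substituted aryl;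
   - poor face selection by the ligand.

   The fallback uses the known Lewis-acid coupling of a flavan-4-yl cation with a flavan nucleophile. It sets out from compound 2 and commercial (−)-epigallocatechin F1. The five phenols of F1 are benzylated (BnBr, K2CO3, DMF) to 5,7,3',4',5'-penta-O-benzylepigallocatechin F2. DDQ with ethylene glycol in CH2Cl2 oxidises C4 and should give 4β-(2-hydroxyethoxy)-penta-O-benzylepigallocatechin F3. TiCl4 in CH2Cl2 (−78 → 0 °C) ionises F3, and C8 of 2 (fourfold excess, to suppress oligomers) should capture the cation trans to the 3-hydroxyl, giving nona-O-benzyl epigallocatechin-(4β→8)-catechin F4. Hydrogenolysis of F4 (H2, Pd(OH)2/C) gives the target, so the fallback comes back to the route at compound 29.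

2. Step 18. The electron-rich benzylic oxyphosphonium may ionise before displacement, which would erode the inversion and let the 2,3-trans isomer form. The azodicarboxylate may also attack the trihydroxyphenyl ring, or the 7-hydroxyl may react intermolecularly. The fallback sets out from ketone 24 and bypasses steps 16–18. Catalytic HCl in MeOH/THF (40 °C) removes the three MOM groups, and an ortho phenol adds to the C2 ketone to give the cyclic methyl ketal (2-methoxyflavan) F5 as C2 epimers. Ionic hydrogenation with Et3SiH and BF3·OEt2 (CH2Cl2, −78 °C) reduces the 2-aryl oxocarbenium ion. Hydride should enter axially, anti to the pseudo-axial 3-benzyloxy group, which places the B ring cis to O3. This gives compound 28, where the fallback comes back to the route.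

3. Step 7. Vinylidene formation may be slow on the di-ortho-substituted aryl alkyne, so that ordinary syn-hydroboration (E isomer), Z→E isomerisation or low conversion takes over. The fallback sets out from aldehyde 6 and bypasses alkyne 7. Stork–Zhao olefination (Ph3P+CH2I I−, NaHMDS, THF/DMPU, −78 °C) should give the (Z)-vinyl iodide F6. Iodine–lithium exchange with t-BuLi at −78 °C (alkene geometry retained), trapping with B(OMe)3 and esterification of the crude boronate with diol 9 give compound 11, where the fallback comes back to the route.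

Further compounds
F1 | step 12 | (−)-epigallocatechin, (2R,3R), commercial | O[C@@H]1Cc2c(O)cc(O)cc2O[C@@H]1c1cc(O)c(O)c(O)c1
F2 | step 12 | 5,7,3',4',5'-penta-O-benzyl-(−)-epigallocatechin | O[C@@H]1Cc2c(OCc3ccccc3)cc(OCc3ccccc3)cc2O[C@@H]1c1cc(OCc2ccccc2)c(OCc2ccccc2)c(OCc2ccccc2)c1
F3 | step 12 | 4β-(2-hydroxyethoxy)-5,7,3',4',5'-penta-O-benzylepigallocatechin (2,3-cis-3,4-trans) | C(Oc1cc(OCc3ccccc3)c2c(c1)O[C@H](c1cc(OCc3ccccc3)c(OCc3ccccc3)c(OCc3ccccc3)c1)[C@H](O)[C@H]2OCCO)c1ccccc1
F4 | step 12 | 5,7,3',4',5'-penta-O-benzylepigallocatechin-(4β→8)-5,7,3',4'-tetra-O-benzylcatechin | C(Oc1cc(OCc3ccccc3)c2c(c1)O[C@H](c1cc(OCc3ccccc3)c(OCc3ccccc3)c(OCc3ccccc3)c1)[C@H](O)[C@H]2c1c(OCc3ccccc3)cc(OCc3ccccc3)c2c1O[C@H](c1ccc(OCc3ccccc3)c(OCc3ccccc3)c1)[C@@H](O)C2)c1ccccc1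
F5 | step 18 | 2-methoxy cyclic ketal of the upper unit (3R,4R; C2 epimers; 5-OH and 7-OH free; 3-O-benzyl), bonded at C4 to penta-O-benzylcatechin C8 | Oc1cc(O)c2c(c1)OC(OC)(c1cc(OCc3ccccc3)c(OCc3ccccc3)c(OCc3ccccc3)c1)[C@H](OCc3ccccc3)[C@H]2c1c(OCc3ccccc3)cc(OCc3ccccc3)c2c1O[C@H](c1ccc(OCc3ccccc3)c(OCc3ccccc3)c1)[C@@H](OCc3ccccc3)C2
F6 | step 7 | 8-[(Z)-2-iodovinyl]-3,5,7,3',4'-penta-O-benzylcatechin | I/C=C\c1c(OCc3ccccc3)cc(OCc3ccccc3)c2c1O[C@H](c1ccc(OCc3ccccc3)c(OCc3ccccc3)c1)[C@@H](OCc3ccccc3)C2
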